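**Retrosynthetic overview**
- Target ⇐ methyl ester cleavage ⇐ hydroxymethyl-directed reduction of the C5 ketone ⇐ hydroxymethyl-directed asymmetric nucleophilic epoxidation of a 2,3,5-trisubstituted benzoquinone (C1 and C6 are set there, C5 follows from them).
- Quinone ⇐ one-pot oxidative unmasking of a benzodioxin-protected hydroquinone; heptenyl group ⇐ Suzuki coupling of an ortho-iodophenol with the (E)-alkenylboronate from hept-1-yne.
- Key disconnection: the aryl C–CH2 bond of the complete (E)-enoate side chain ⇐ photo-Claisen radical-pair 1,3-shift of an aryl allyl ether (O to C, linear connectivity).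
- Ether ⇐ hydroquinone + methyl (E)-4-bromo-2-methylbut-2-enoate + formaldehyde (boronate-templated ortho-hydroxymethylation, acetonide).
- Ring order: the carbocycle is bought as hydroquinone; a protecting 1,3-dioxin ring is made in step 2 and destroyed in step 6; the oxirane, the only ring made for the target, is formed in step 7.

Assumption: the SMILES is read as the (1S,5S,6S) enantiomer (C5–OH cis to the oxirane oxygen, side chain on the opposite face), and methyl (E)-4-bromo-2-methylbut-2-enoate is taken as a catalogue compound.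

**Step 1**
Reactants: 1 hydroquinone; 2 methyl (E)-4-bromo-2-methylbut-2-enoate
Product: 3 methyl (E)-4-(4-hydroxyphenoxy)-2-methylbut-2-enoate
Conditions: K2CO3, acetone, reflux, N2 (1 in threefold excess)
Reagents that add atoms: none
Why: Williamson ether synthesis, SN2 displacement of the primary allylic bromide by the phenoxide; the excess of 1 keeps bis-alkylation low and the (E)-enoate is not touched.

**Step 2**
Reactants: 3 methyl (E)-4-(4-hydroxyphenoxy)-2-methylbut-2-enoate; 4 formaldehyde (as paraformaldehyde)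
Product: 7 methyl (E)-4-[(2,2-dimethyl-4H-1,3-benzodioxin-6-yl)oxy]-2-methylbut-2-enoate, via cyclic phenylboronate 5 (not isolated), via saligenin-type diol 6 (not isolated)
Conditions: PhB(OH)2, (CH2O)n, EtCO2H (cat.), PhMe, reflux, Dean–Stark; concentrate; then pinacol, Me2C(OMe)2, TsOH (cat.), rt
Reagents that add atoms: 2,2-dimethoxypropane, COC(C)(C)OC
Why: boronate-templated ortho-hydroxymethylation of a phenol (Nagata type), in which the aryl phenylboronate delivers formaldehyde to the ortho carbon (both ortho sites are equivalent); pinacol then strips boron and the diol is closed to the acetonide by acid-catalysed ketalisation.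

**Step 3**
Reactants: 7 methyl (E)-4-[(2,2-dimethyl-4H-1,3-benzodioxin-6-yl)oxy]-2-methylbut-2-enoate
Product: 8 methyl (E)-4-(6-hydroxy-2,2-dimethyl-4H-1,3-benzodioxin-7-yl)-2-methylbut-2-enoate
Conditions: hν (254 nm, quartz), degassed cyclohexane, 0.01 M, 20 °C, to about 70% conversion, 7 recovered
Reagents that add atoms: none
Why: key step, photo-Claisen rearrangement: the excited aryl ether breaks its ArO–CH2 bond to a caged phenoxyl/allyl radical pair, which recombines at the less hindered ortho carbon C7 (para carries oxygen, and a para adduct cannot tautomerise and cleaves again) through the unsubstituted CH2 end of the ester-stabilised allyl radical, so the whole chain arrives with linear connectivity that a thermal [3,3] shift cannot give, and with its E geometry kept because the allyl radical does not rotate within the cage lifetime.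

**Step 4**
Reactants: 8 methyl (E)-4-(6-hydroxy-2,2-dimethyl-4H-1,3-benzodioxin-7-yl)-2-methylbut-2-enoate
Product: 9 methyl (E)-4-(6-hydroxy-5-iodo-2,2-dimethyl-4H-1,3-benzodioxin-7-yl)-2-methylbut-2-enoate
Conditions: NIS, DMF, 0 °C, dark
Reagents that add atoms: N-iodosuccinimide, O=C1CCC(=O)N1I
Why: electrophilic aromatic iodination at the only free position ortho to the phenol, which is also para to the ring-acetal oxygen; neutral conditions spare the acetonide.

**Step 5**
Reactants: 9 methyl (E)-4-(6-hydroxy-5-iodo-2,2-dimethyl-4H-1,3-benzodioxin-7-yl)-2-methylbut-2-enoate; 10 hept-1-yne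
Product: 12 methyl (E)-4-{5-[(E)-hept-1-enyl]-6-hydroxy-2,2-dimethyl-4H-1,3-benzodioxin-7-yl}-2-methylbut-2-enoate, via (E)-heptenyl catechol boronate 11 (not isolated)
Conditions: 10, catecholborane, neat, 70 °C; then 9, Pd(OAc)2 (3 mol %), SPhos (6 mol %), K3PO4, THF/H2O, 40 °C
Reagents that add atoms: none
Why: syn-hydroboration of the terminal alkyne gives the (E)-alkenylboronate and Suzuki–Miyaura coupling transfers it with retention of geometry; the weak base and low temperature keep the phenoxide from adding to the α-methyl enoate.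

**Step 6**
Reactants: 12 methyl (E)-4-{5-[(E)-hept-1-enyl]-6-hydroxy-2,2-dimethyl-4H-1,3-benzodioxin-7-yl}-2-methylbut-2-enoate
Product: 13 methyl (E)-4-{5-[(E)-hept-1-enyl]-4-(hydroxymethyl)-3,6-dioxocyclohexa-1,4-dien-1-yl}-2-methylbut-2-enoate
Conditions: PhI(OAc)2, MeCN/H2O (4:1), 0 °C
Reagents that add atoms: water, O
Why: oxidation of a para-alkoxyphenol by trivalent iodine: water adds to the oxygen-bearing para carbon and the hemiketal collapses to the quinone, expelling the acetal oxygen, which loses acetone and frees the hydroxymethyl group in the same operation.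

**Step 7**
Reactants: 13 methyl (E)-4-{5-[(E)-hept-1-enyl]-4-(hydroxymethyl)-3,6-dioxocyclohexa-1,4-dien-1-yl}-2-methylbut-2-enoate
Product: 14 methyl (E)-4-[(1S,6R)-3-[(E)-hept-1-enyl]-4-(hydroxymethyl)-2,5-dioxo-7-oxabicyclo[4.1.0]hept-3-en-1-yl]-2-methylbut-2-enoate
Conditions: Ph3COOH, NaN(SiMe3)2, D-(−)-diisopropyl tartrate, 4 Å MS, PhMe, −50 °C; NH4Cl (aq)
Reagents that add atoms: trityl hydroperoxide, OOC(c1ccccc1)(c1ccccc1)c1ccccc1
Why: Proposed new method: the trityl peroxide anion, held in a sodium tartrate aggregate that is also bound to the primary alkoxide, adds to the unsubstituted β-carbon of the less substituted quinone double bond (the other one is tetrasubstituted and diene-conjugated) and the enolate closes the oxirane, fixing C1 and C6 together; the closest known reaction is the hydroxyl-directed tartrate-mediated Weitz–Scheffer epoxidation of hydroxymethyl quinone monoketals, from which the D-tartrate is assigned to the (1S,6R) face by analogy and from memory (the L-tartrate gives the mirror image and is used if the first assay shows the opposite sense).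

**Step 8**
Reactants: 14 methyl (E)-4-[(1S,6R)-3-[(E)-hept-1-enyl]-4-(hydroxymethyl)-2,5-dioxo-7-oxabicyclo[4.1.0]hept-3-en-1-yl]-2-methylbut-2-enoate
Product: 15 methyl (E)-4-[(1S,5S,6S)-3-[(E)-hept-1-enyl]-5-hydroxy-4-(hydroxymethyl)-2-oxo-7-oxabicyclo[4.1.0]hept-3-en-1-yl]-2-methylbut-2-enoate
Conditions: Me4NBH(OAc)3, MeCN/AcOH (1:1), −30 °C
Reagents that add atoms: none
Why: hydroxyl-directed reduction (Saksena–Evans type): the primary alcohol exchanges onto boron and hydride is passed through a six-membered transition state only to the adjacent C5 ketone (the C2 ketone and the ester have no such anchor), from the face opposite to the oxirane oxygen (anti to the α C–O bond), which gives the 5S carbinol with OH cis to the epoxide.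

**Step 9**
Reactants: 15 methyl (E)-4-[(1S,5S,6S)-3-[(E)-hept-1-enyl]-5-hydroxy-4-(hydroxymethyl)-2-oxo-7-oxabicyclo[4.1.0]hept-3-en-1-yl]-2-methylbut-2-enoate
Product: 16 (E)-4-[(1S,5S,6S)-3-[(E)-hept-1-enyl]-5-hydroxy-4-(hydroxymethyl)-2-oxo-7-oxabicyclo[4.1.0]hept-3-en-1-yl]-2-methylbut-2-enoic acid
Conditions: Me3SnOH, ClCH2CH2Cl, 70 °C; cold 0.1 M HCl wash
Reagents that add atoms: trimethyltin hydroxide, C[Sn](C)(C)O
Why: tin-assisted acyl–oxygen ester hydrolysis under near-neutral conditions, chosen to spare the epoxide, the enone and the allylic alcohol; no stereocentre is touched.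

**Compound list**
1 | hydroquinone (benzene-1,4-diol) | Oc1ccc(O)cc1 | starting material
2 | methyl (E)-4-bromo-2-methylbut-2-enoate | COC(=O)/C(C)=C/CBr | starting material
3 | methyl (E)-4-(4-hydroxyphenoxy)-2-methylbut-2-enoate | COC(=O)/C(C)=C/COc1ccc(O)cc1 | intermediate
4 | formaldehyde (used as paraformaldehyde) | C=O | starting material
5 | methyl (E)-2-methyl-4-[(2-phenyl-4H-1,3,2-benzodioxaborinin-6-yl)oxy]but-2-enoate | COC(=O)/C(C)=C/COc1ccc2OB(OCc2c1)c1ccccc1 | intermediate
6 | methyl (E)-4-[4-hydroxy-3-(hydroxymethyl)phenoxy]-2-methylbut-2-enoate | COC(=O)/C(C)=C/COc1ccc(O)c(CO)c1 | intermediate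
7 | methyl (E)-4-[(2,2-dimethyl-4H-1,3-benzodioxin-6-yl)oxy]-2-methylbut-2-enoate | COC(=O)/C(C)=C/COc1ccc2OC(C)(C)OCc2c1 | intermediate
8 | methyl (E)-4-(6-hydroxy-2,2-dimethyl-4H-1,3-benzodioxin-7-yl)-2-methylbut-2-enoate | COC(=O)/C(C)=C/Cc1cc2OC(C)(C)OCc2cc1O | intermediate
9 | methyl (E)-4-(6-hydroxy-5-iodo-2,2-dimethyl-4H-1,3-benzodioxin-7-yl)-2-methylbut-2-enoate | COC(=O)/C(C)=C/Cc1cc2OC(C)(C)OCc2c(I)c1O | intermediate
10 | hept-1-yne | CCCCCC#C | starting material
11 | 2-[(E)-hept-1-enyl]-1,3,2-benzodioxaborole | CCCCC/C=C/B1Oc2ccccc2O1 | intermediate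
12 | methyl (E)-4-{5-[(E)-hept-1-enyl]-6-hydroxy-2,2-dimethyl-4H-1,3-benzodioxin-7-yl}-2-methylbut-2-enoate | CCCCC/C=C/c1c(O)c(C/C=C(\C)C(=O)OC)cc2OC(C)(C)OCc12 | intermediate
13 | methyl (E)-4-{5-[(E)-hept-1-enyl]-4-(hydroxymethyl)-3,6-dioxocyclohexa-1,4-dien-1-yl}-2-methylbut-2-enoate | CCCCC/C=C/C1=C(CO)C(=O)C=C(C/C=C(\C)C(=O)OC)C1=O | intermediate
14 | methyl (E)-4-[(1S,6R)-3-[(E)-hept-1-enyl]-4-(hydroxymethyl)-2,5-dioxo-7-oxabicyclo[4.1.0]hept-3-en-1-yl]-2-methylbut-2-enoate | CCCCC/C=C/C1=C(CO)C(=O)[C@@H]2O[C@]2(C/C=C(\C)C(=O)OC)C1=O | intermediate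
15 | methyl (E)-4-[(1S,5S,6S)-3-[(E)-hept-1-enyl]-5-hydroxy-4-(hydroxymethyl)-2-oxo-7-oxabicyclo[4.1.0]hept-3-en-1-yl]-2-methylbut-2-enoate | CCCCC/C=C/C1=C(CO)[C@H](O)[C@@H]2O[C@]2(C/C=C(\C)C(=O)OC)C1=O | intermediate
16 | (E)-4-[(1S,5S,6S)-3-[(E)-hept-1-enyl]-5-hydroxy-4-(hydroxymethyl)-2-oxo-7-oxabicyclo[4.1.0]hept-3-en-1-yl]-2-methylbut-2-enoic acid | CCCCC/C=C/C1=C(CO)[C@H](O)[C@@H]2O[C@]2(C/C=C(\C)C(=O)O)C1=O | target

**Totals and risks**
Total step count: 9. Longest linear sequence: 9 steps (1 to 16); hept-1-yne enters in step 5 and is hydroborated in the same flask.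

Most likely to fail, step 3 (photo-Claisen). The risks are cage escape to the free phenol, some attack at C5, E/Z leakage of the enoate under UV light and secondary photochemistry of 8; a yield of 35–50% is what this reaction class usually gives. Fallback: put the chain on by ionic phenoxide C-alkylation. It sets out from 1: boronate-templated hydroxymethylation with 4 gives 2-phenyl-4H-1,3,2-benzodioxaborinin-6-ol F1, pinacol frees 2-(hydroxymethyl)benzene-1,4-diol F2, and Me2C(OMe)2/TsOH gives 2,2-dimethyl-4H-1,3-benzodioxin-6-ol F3. The sodium salt of F3 (NaH, toluene, heterogeneous, 60 °C) is alkylated by 2 on carbon at the less hindered ortho position, the tight ion pair in a non-polar solvent favouring C over O. This gives 8, where the route is rejoined; O-alkylated material is 7 and is recycled.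

Second, step 7 (asymmetric epoxidation of a free quinone). The risks are a fast undirected background reaction (low ee), an unverified facial sense, and base-induced isomerisation of the doubly allylic CH2 of the side chain. Fallback: give up induction and separate enantiomers. It sets out from 13: t-BuOOH/DBU in CH2Cl2 at −20 °C gives the racemic epoxyquinone ester F4, the reduction of step 8 gives the racemic epoxyquinol ester F5, and preparative chromatography on a chiral stationary phase (amylose carbamate, supercritical CO2/MeOH) separates 15 from its (1R,5R,6R) enantiomer F6. The route is rejoined at 15.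

Third, step 9 (late ester cleavage). The α-methyl enoate is a slow ester and 15 may not survive prolonged heating with the tin reagent. Fallback: remove the ester while the ring is still aromatic and carry the free acid. It sets out from 12: Me3SnOH in ClCH2CH2Cl at 80 °C gives (E)-4-{5-[(E)-hept-1-enyl]-6-hydroxy-2,2-dimethyl-4H-1,3-benzodioxin-7-yl}-2-methylbut-2-enoic acid F7. PhI(OAc)2 in MeCN/H2O then gives the quinone acid F8, and the epoxidation of step 7 with one more equivalent of NaN(SiMe3)2 gives the epoxyquinone acid F9. The borohydride reduction of step 8, which tolerates the carboxylic acid, then gives 16 directly.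

**Further compounds**
F1 | step 3 | 2-phenyl-4H-1,3,2-benzodioxaborinin-6-ol | Oc1ccc2OB(OCc2c1)c1ccccc1
F2 | step 3 | 2-(hydroxymethyl)benzene-1,4-diol | OCc1cc(O)ccc1O
F3 | step 3 | 2,2-dimethyl-4H-1,3-benzodioxin-6-ol | CC1(C)OCc2cc(O)ccc2O1
F4 | step 7 | racemic epoxyquinone ester (1:1 mixture of 14 and its (1R,6S) enantiomer) | CCCCC/C=C/C1=C(CO)C(=O)[C@@H]2O[C@]2(C/C=C(\C)C(=O)OC)C1=O.CCCCC/C=C/C1=C(CO)C(=O)[C@H]2O[C@@]2(C/C=C(\C)C(=O)OC)C1=O
F5 | step 7 | racemic epoxyquinol ester (1:1 mixture of 15 and its (1R,5R,6R) enantiomer) | CCCCC/C=C/C1=C(CO)[C@H](O)[C@@H]2O[C@]2(C/C=C(\C)C(=O)OC)C1=O.CCCCC/C=C/C1=C(CO)[C@@H](O)[C@H]2O[C@@]2(C/C=C(\C)C(=O)OC)C1=O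
F6 | step 7 | methyl (E)-4-[(1R,5R,6R)-3-[(E)-hept-1-enyl]-5-hydroxy-4-(hydroxymethyl)-2-oxo-7-oxabicyclo[4.1.0]hept-3-en-1-yl]-2-methylbut-2-enoate | CCCCC/C=C/C1=C(CO)[C@@H](O)[C@H]2O[C@@]2(C/C=C(\C)C(=O)OC)C1=O
F7 | step 9 | (E)-4-{5-[(E)-hept-1-enyl]-6-hydroxy-2,2-dimethyl-4H-1,3-benzodioxin-7-yl}-2-methylbut-2-enoic acid | CCCCC/C=C/c1c(O)c(C/C=C(\C)C(=O)O)cc2OC(C)(C)OCc12
F8 | step 9 | (E)-4-{5-[(E)-hept-1-enyl]-4-(hydroxymethyl)-3,6-dioxocyclohexa-1,4-dien-1-yl}-2-methylbut-2-enoic acid | CCCCC/C=C/C1=C(CO)C(=O)C=C(C/C=C(\C)C(=O)O)C1=O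
F9 | step 9 | (E)-4-[(1S,6R)-3-[(E)-hept-1-enyl]-4-(hydroxymethyl)-2,5-dioxo-7-oxabicyclo[4.1.0]hept-3-en-1-yl]-2-methylbut-2-enoic acid | CCCCC/C=C/C1=C(CO)C(=O)[C@@H]2O[C@]2(C/C=C(\C)C(=O)O)C1=O
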